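**Plan**
1. Cuts (core numbering: C-2 lactone carbonyl, C-1/C-5 ring fusion, C-6 aryl carbon, O-7, C-8): the side chain at its carbinol C–C bond (aldol) and at ArO–CH2; the tetrahydrofuran ring at C-6–O-7 and C-6–H; the aryl–C-6 bond; the two CH2O–C bonds at C-1 and C-5.
2. Enabling feature: the ether ring C-6/O-7/C-8/C-1/C-5 is a reduced cyclic hemiketal of an aryl ketone. With C-6 as a carbonyl the core is a C2-symmetric bis-lactone with two equivalent carbonyls, so one aryllithium addition marks C-6 with no regiochemical issue.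
3. Forward order: succinyl bis-imide → two successive alkylations → bis-lactone 9 (lactone ring formed) → ring-opening arylation to hydroxy ketone 13 → tetrahydrofuran ring closed last by reductive cycloetherification → phenol → aryloxyacetyl imide → anti-aldol with vanillin → reductive removal of the auxiliary.
4. Stereochemistry: C-1 and C-5 come from (S)-4-benzyloxazolidin-2-one in two auxiliary-controlled alkylations. C-6 is relayed from them by hydride delivery to the convex face of the bicyclic oxocarbenium ion (aryl endo, H-1/H-5/H-6 all cis). The erythro (1R,2S) side chain comes from the same auxiliary by a magnesium-catalysed anti-aldol.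

Key step: step 7

Remark on the chemistry: 13 is drawn as the open hydroxy ketone (its ring tautomer 14 enters the same cation), 18 is taken as a purchasable reagent, and the sense of induction in step 10 is taken from the chelated-enolate model.

Step 1
Reactants: 1 (S)-4-benzyloxazolidin-2-one (2 equiv); 2 succinyl chloride
Product: 3 1,4-bis[(4S)-4-benzyl-2-oxo-1,3-oxazolidin-3-yl]butane-1,4-dione
Conditions: n-BuLi (2 equiv), THF, −78 °C; then 2 (1 equiv), −78 → 0 °C
Reagents that add atoms: none
Why: Double N-acylation of the lithiated oxazolidinone by the diacid chloride (standard imide formation) should give the C2-symmetric bis-imide; no stereocentre is formed.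

Step 2
Reactants: 3 bis-imide; 4 benzyl chloromethyl ether
Product: 5 (2R)-2-[(benzyloxy)methyl]-1,4-bis[(4S)-4-benzyl-2-oxo-1,3-oxazolidin-3-yl]butane-1,4-dione
Conditions: TiCl4 (1.05 equiv), i-Pr2NEt (1.1 equiv), CH2Cl2, 0 °C; then 4 (1.5 equiv), 0 °C → rt
Reagents that add atoms: none
Why: Evans alkylation of a titanium enolate: soft enolisation of one TiCl4-chelated imide gives the Z enolate and 4 attacks the face opposite the 4-benzyl group, which should set the new centre R; recovered 3 is recycled and any 6 formed by a second alkylation is simply the product of step 3.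

Step 3
Reactants: 5 monoalkylated bis-imide; 4 benzyl chloromethyl ether
Product: 6 (2R,3R)-2,3-bis[(benzyloxy)methyl]-1,4-bis[(4S)-4-benzyl-2-oxo-1,3-oxazolidin-3-yl]butane-1,4-dione
Conditions: TiCl4 (1.05 equiv), i-Pr2NEt (1.1 equiv), CH2Cl2, 0 °C; then 4 (2 equiv), 0 °C → rt
Reagents that add atoms: none
Why: Second Evans alkylation of a titanium enolate: only the unbranched CH2 of 5 enolises readily, and its own (S)-auxiliary again directs 4 to the face opposite the benzyl group, so the second centre should also come out R and the product is C2-symmetric.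

Step 4
Reactants: 6 bis(benzyloxymethyl) bis-imide
Product: 9 (1R,5R)-3,7-dioxabicyclo[3.3.0]octane-2,6-dione, via diol bis-imide 7 (not isolated), via hydroxy lactone imide 8 (not isolated)
Conditions: H2 (1 atm), 10% Pd/C, EtOAc, rt; filter; camphorsulfonic acid (cat.), CH2Cl2, rt
Reagents that add atoms: none
Why: Hydrogenolysis of the two alkyl benzyl ethers frees primary alcohols that each sit γ to the distal imide carbonyl, so acid-catalysed 5-exo-trig acyl transfer (lactonisation with loss of the auxiliary) should occur twice and give the cis-fused bis-lactone, the only fusion the (R,R) configuration permits, with no stereocentre touched.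

Step 5
Reactants: 10 4-bromo-2,6-dimethoxyphenol
Product: 11 2-(benzyloxy)-5-bromo-1,3-dimethoxybenzene
Conditions: BnBr, K2CO3, DMF, rt
Reagents that add atoms: benzyl bromide, BrCc1ccccc1
Why: Williamson etherification of the phenoxide protects the phenol for the organolithium step.

Step 6
Reactants: 11 aryl bromide; 9 bis-lactone (1.5 equiv)
Product: 13 (3R,4R)-4-[4-(benzyloxy)-3,5-dimethoxybenzoyl]-3-(hydroxymethyl)oxolan-2-one, via aryllithium 12 (not isolated)
Conditions: 11, n-BuLi (1 equiv), THF, −78 °C; add to 9, THF, −78 °C; AcOH, −78 °C; used promptly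
Reagents that add atoms: none
Why: Bromine–lithium exchange followed by addition of the aryllithium to a lactone carbonyl; the two carbonyls of 9 are homotopic through its C2 axis, so no regiochemical choice exists, the lithium hemiketalate resists a second addition until the cold quench, inverse addition to excess 9 limits bis-addition, and the two stereocentres are not touched.

Step 7
Reactants: 13 hydroxy ketone
Product: 16 (1R,5R,6R)-6-[4-(benzyloxy)-3,5-dimethoxyphenyl]-3,7-dioxabicyclo[3.3.0]octan-2-one, via cyclic hemiketal 14 (not isolated), via oxocarbenium triflate 15 (not isolated)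
Conditions: Et3SiH (3 equiv), Me3SiOTf (0.3 equiv), CH2Cl2, −78 → −40 °C; Et3N, then aq. NaHCO3
Reagents that add atoms: none
Why: The silyl triflate (triflic acid after the first turnover) activates the aryl ketone, the primary hydroxyl adds to give hemiketal 14, this ionises to the 2-aryl oxocarbenium ion 15, and Et3SiH transfers hydride to C-6. The closest known reaction type is the ionic hydrogenation of aryl lactols and hydroxy ketones with a silane and a Lewis acid (reductive cycloetherification, as used for C-aryl glycosides). The tetrahydrofuran ring closes by 5-exo-trig attack of O-7 on the ketone carbon C-6, and the C-6–H bond is then made on the cyclic cation. The new stereocentre C-6 is controlled by the cis-fused 3,7-dioxabicyclo[3.3.0]octane shape of 15: hydride should enter on the convex face, syn to H-5 and H-1, which places the aryl group endo and gives the all-cis (1R,5R,6R) array. The step needs kinetic facial selectivity without later acid-induced reopening of the benzylic ether, and chemoselectivity over the lactone; low temperature, sub-stoichiometric acid and an amine quench serve the first, and the lactone carbonyl cannot form a comparably stabilised cation. Enolisation of 15 towards C-5 is harmless, because reprotonation can only regenerate the cis-fused ion.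

Step 8
Reactants: 16 bicyclic benzyl ether
Product: 17 (1R,5R,6R)-6-(4-hydroxy-3,5-dimethoxyphenyl)-3,7-dioxabicyclo[3.3.0]octan-2-one
Conditions: H2 (1 atm), 10% Pd/C, EtOAc, rt
Reagents that add atoms: none
Why: Hydrogenolysis of the aryl benzyl ether is much faster than that of the hindered cyclic benzylic ether, so the phenol should be freed with the ring and C-6 intact.

Step 9
Reactants: 17 phenol; 18 (S)-4-benzyl-3-(chloroacetyl)oxazolidin-2-one
Product: 19 (4S)-4-benzyl-3-({2,6-dimethoxy-4-[(1R,5R,6R)-2-oxo-3,7-dioxabicyclo[3.3.0]oct-6-yl]phenoxy}acetyl)-1,3-oxazolidin-2-one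
Conditions: K2CO3, NaI (cat.), DMF, rt
Reagents that add atoms: none
Why: Williamson O-alkylation (SN2 at the activated α-halo imide, iodide catalysis by in situ Finkelstein exchange) under conditions too mild to open the lactone or epimerise C-6.

Step 10
Reactants: 19 aryloxyacetyl imide; 20 vanillin (1.3 equiv)
Product: 23 (4S)-4-benzyl-3-[(2R,3R)-2-{2,6-dimethoxy-4-[(1R,5R,6R)-2-oxo-3,7-dioxabicyclo[3.3.0]oct-6-yl]phenoxy}-3-hydroxy-3-(4-hydroxy-3-methoxyphenyl)propanoyl]-1,3-oxazolidin-2-one, via silylated vanillin 21 (not isolated), via bis-silylated aldol adduct 22 (not isolated)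
Conditions: 20, Et3N (4 equiv), Me3SiCl (3.5 equiv), EtOAc, rt; then 19, MgCl2 (0.2 equiv), rt; then 1 M aq. citric acid, THF, 0 °C
Reagents that add atoms: none
Why: Magnesium halide-catalysed direct anti-aldol of an N-acyloxazolidinone: Et3N enolises the MgCl2-chelated imide to the Z enolate, which should add to the in situ silylated aldehyde 21 through a boat-like transition state on the face opposite the auxiliary benzyl group (α-carbon R) with anti topicity (carbinol carbon R), Me3SiCl trapping the aldolate, turning the catalyst over and masking the phenol until the mild acidic work-up.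

Step 11
Reactants: 23 aldol adduct
Product: 24 CNP0398772.1 (target)
Conditions: NaBH4, THF–H2O (4:1), 0 °C → rt
Reagents that add atoms: none
Why: Borohydride reduces the activated exocyclic imide carbonyl (reductive removal of the oxazolidinone) much faster than the lactone, so the primary alcohol should form without touching any stereocentre, the descriptor of the aryloxy carbon changing from R to S only through the change in priorities.

**Compound list**
1 | (S)-4-benzyloxazolidin-2-one | O=C1N[C@@H](Cc2ccccc2)CO1 | starting material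
2 | succinyl chloride | O=C(Cl)CCC(Cl)=O | starting material
3 | 1,4-bis[(4S)-4-benzyl-2-oxo-1,3-oxazolidin-3-yl]butane-1,4-dione | O=C(CCC(=O)N1[C@@H](Cc2ccccc2)COC1=O)N1[C@@H](Cc2ccccc2)COC1=O | intermediate
4 | benzyl chloromethyl ether | ClCOCc1ccccc1 | starting material
5 | (2R)-2-[(benzyloxy)methyl]-1,4-bis[(4S)-4-benzyl-2-oxo-1,3-oxazolidin-3-yl]butane-1,4-dione | O=C(C[C@H](COCc1ccccc1)C(=O)N1[C@@H](Cc2ccccc2)COC1=O)N1[C@@H](Cc2ccccc2)COC1=O | intermediate
6 | (2R,3R)-2,3-bis[(benzyloxy)methyl]-1,4-bis[(4S)-4-benzyl-2-oxo-1,3-oxazolidin-3-yl]butane-1,4-dione | O=C([C@@H](COCc1ccccc1)[C@H](COCc1ccccc1)C(=O)N1[C@@H](Cc2ccccc2)COC1=O)N1[C@@H](Cc2ccccc2)COC1=O | intermediate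
7 | (2R,3R)-2,3-bis(hydroxymethyl)-1,4-bis[(4S)-4-benzyl-2-oxo-1,3-oxazolidin-3-yl]butane-1,4-dione | O=C([C@@H](CO)[C@H](CO)C(=O)N1[C@@H](Cc2ccccc2)COC1=O)N1[C@@H](Cc2ccccc2)COC1=O | intermediate (not isolated)
8 | (4S)-4-benzyl-3-{[(3R,4R)-4-(hydroxymethyl)-5-oxooxolan-3-yl]carbonyl}-1,3-oxazolidin-2-one | O=C1OC[C@H](C(=O)N2[C@@H](Cc3ccccc3)COC2=O)[C@@H]1CO | intermediate (not isolated)
9 | (1R,5R)-3,7-dioxabicyclo[3.3.0]octane-2,6-dione | O=C1OC[C@@H]2C(=O)OC[C@@H]21 | intermediate
10 | 4-bromo-2,6-dimethoxyphenol | COc1cc(Br)cc(OC)c1O | starting material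
11 | 2-(benzyloxy)-5-bromo-1,3-dimethoxybenzene | COc1cc(Br)cc(OC)c1OCc1ccccc1 | intermediate
12 | [4-(benzyloxy)-3,5-dimethoxyphenyl]lithium | COc1cc([Li])cc(OC)c1OCc1ccccc1 | intermediate (not isolated)
13 | (3R,4R)-4-[4-(benzyloxy)-3,5-dimethoxybenzoyl]-3-(hydroxymethyl)oxolan-2-one | OC[C@@H]1C(=O)OC[C@@H]1C(=O)c1cc(OC)c(OCc2ccccc2)c(OC)c1 | intermediate
14 | (1R,5R)-6-[4-(benzyloxy)-3,5-dimethoxyphenyl]-6-hydroxy-3,7-dioxabicyclo[3.3.0]octan-2-one (both configurations at C-6) | OC1(c2cc(OC)c(OCc3ccccc3)c(OC)c2)OC[C@@H]2C(=O)OC[C@@H]21 | intermediate (not isolated)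
15 | (1R,5R)-6-[4-(benzyloxy)-3,5-dimethoxyphenyl]-2-oxo-3-oxa-7-oxoniabicyclo[3.3.0]oct-6-ene triflate | COc1cc(cc(OC)c1OCc1ccccc1)C1=[O+]C[C@@H]2C(=O)OC[C@@H]21.[O-]S(=O)(=O)C(F)(F)F | intermediate (not isolated)
16 | (1R,5R,6R)-6-[4-(benzyloxy)-3,5-dimethoxyphenyl]-3,7-dioxabicyclo[3.3.0]octan-2-one | COc1cc(cc(OC)c1OCc1ccccc1)[C@@H]1OC[C@@H]2C(=O)OC[C@@H]21 | intermediate
17 | (1R,5R,6R)-6-(4-hydroxy-3,5-dimethoxyphenyl)-3,7-dioxabicyclo[3.3.0]octan-2-one | COc1cc(cc(OC)c1O)[C@@H]1OC[C@@H]2C(=O)OC[C@@H]21 | intermediate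
18 | (S)-4-benzyl-3-(chloroacetyl)oxazolidin-2-one | O=C(CCl)N1[C@@H](Cc2ccccc2)COC1=O | starting material
19 | (4S)-4-benzyl-3-({2,6-dimethoxy-4-[(1R,5R,6R)-2-oxo-3,7-dioxabicyclo[3.3.0]oct-6-yl]phenoxy}acetyl)-1,3-oxazolidin-2-one | O=C(COc1c(OC)cc(cc1OC)[C@@H]1OC[C@@H]2C(=O)OC[C@@H]21)N1[C@@H](Cc2ccccc2)COC1=O | intermediate
20 | vanillin | COc1cc(C=O)ccc1O | starting material
21 | 3-methoxy-4-(trimethylsilyloxy)benzaldehyde | COc1cc(C=O)ccc1O[Si](C)(C)C | intermediate (not isolated)
22 | bis(trimethylsilyl) ether of 23 (carbinol and phenol oxygens silylated) | COc1cc([C@@H](O[Si](C)(C)C)[C@H](C(=O)N2[C@@H](Cc3ccccc3)COC2=O)Oc2c(OC)cc(cc2OC)[C@@H]2OC[C@@H]3C(=O)OC[C@@H]32)ccc1O[Si](C)(C)C | intermediate (not isolated)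
23 | (4S)-4-benzyl-3-[(2R,3R)-2-{2,6-dimethoxy-4-[(1R,5R,6R)-2-oxo-3,7-dioxabicyclo[3.3.0]oct-6-yl]phenoxy}-3-hydroxy-3-(4-hydroxy-3-methoxyphenyl)propanoyl]-1,3-oxazolidin-2-one | COc1cc([C@@H](O)[C@H](C(=O)N2[C@@H](Cc3ccccc3)COC2=O)Oc2c(OC)cc(cc2OC)[C@@H]2OC[C@@H]3C(=O)OC[C@@H]32)ccc1O | intermediate
24 | (1R,5R,6R)-6-{4-[(1R,2S)-1,3-dihydroxy-1-(4-hydroxy-3-methoxyphenyl)propan-2-yl]oxy-3,5-dimethoxyphenyl}-3,7-dioxabicyclo[3.3.0]octan-2-one | COc1cc([C@@H](O)[C@H](CO)Oc2c(OC)cc([C@@H]3OC[C@@H]4C(=O)OC[C@@H]43)cc2OC)ccc1O | target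

**Step count**
Total: 11 steps. Longest linear sequence: 10 steps (steps 1, 2, 3, 4, 6, 7, 8, 9, 10, 11); step 5 is a one-step branch.

**Steps most likely to fail**

Step 10. The magnesium-catalysed aldol may show poor anti/syn or facial discrimination with an α-aryloxy imide, or add sluggishly to the electron-rich aldehyde. If only the facial sense were reversed, the (R)-configured reagent would be used in step 9. The fallback sets out from 17 and comes back at 24; it uses the dependable boron-mediated syn aldol and then inverts the carbinol carbon by oxidation and chelation-controlled reduction. 17 is alkylated (K2CO3, NaI, DMF) with (R)-4-benzyl-3-(chloroacetyl)oxazolidin-2-one to the enantiomeric-auxiliary imide F1. Its dibutylboron enolate (Bu2BOTf, i-Pr2NEt, CH2Cl2, −78 → 0 °C, H2O2 work-up) should add to commercial 4-(tert-butyldimethylsilyloxy)-3-methoxybenzaldehyde in the syn sense to give the syn aldol adduct F2, which has the correct aryloxy carbon and the epimeric carbinol. NaBH4 in THF–H2O then gives the threo diol F3, and t-BuMe2SiCl with imidazole silylates the primary alcohol to the silyl ether F4. Dess–Martin periodinane gives the α-aryloxy ketone F5. Zn(BH4)2 in Et2O at −20 °C should reduce it under chelation control (zinc bridging the ketone and aryloxy oxygens, hydride entering past the hydrogen of the adjacent centre) to the anti (erythro) alcohol F6, leaving the lactone alone. Bu4NF with AcOH removes both silyl groups to give 24.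

Step 7. The kinetic endo selectivity may erode through acid-induced reopening of the benzylic ether (epimerisation at C-6). Over-reduction to a ring-opened benzylic methylene compound, direct ionic hydrogenation of the open ketone, or slow funnelling of material epimerised at C-5 on storage of 13 are also possible. The fallback sets out from 13 and comes back at 16 without any cationic intermediate. A catalyst-controlled Corey–Bakshi–Shibata reduction (the B-methyl oxazaborolidine from (S)-diphenylprolinol, BH3·SMe2, THF), with the aryl group acting as the large substituent, should give the (R)-configured benzylic alcohol, diol F7. Mitsunobu cyclodehydration (PPh3, diisopropyl azodicarboxylate, THF) then activates the primary alcohol, which is displaced by the benzylic oxygen, so C-6 keeps its configuration and 16 results.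

Step 6. The aryllithium may deprotonate the bis-lactone, leading to β-elimination of the acyloxy group, or add twice. The fallback sets out from 6 and comes back at 17; it moves the arylation ahead of any lactone. 6 is cleaved with LiOH and H2O2 in THF–H2O at 0 °C to the diacid F8. Coupling with MeNHOMe·HCl (N-ethyl-N′-(3-dimethylaminopropyl)carbodiimide hydrochloride, i-Pr2NEt, CH2Cl2) gives the bis-Weinreb amide F9. Aryllithium 12, made as in step 6 (1 equiv, THF, −78 °C), adds through a chelated tetrahedral intermediate that cannot react again at the same carbonyl and gives the keto amide F10. Hydrogenolysis (H2, 10% Pd/C, EtOAc) removes all three benzyl groups to give the triol F11. F11 lactonises under camphorsulfonic acid catalysis onto the remaining Weinreb amide to the phenolic hydroxy ketone F12. F12 under the conditions of step 7 should give 17 directly.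

Further compounds
F1 | step 10 | (4R)-4-benzyl-3-({2,6-dimethoxy-4-[(1R,5R,6R)-2-oxo-3,7-dioxabicyclo[3.3.0]oct-6-yl]phenoxy}acetyl)-1,3-oxazolidin-2-one | O=C(COc1c(OC)cc(cc1OC)[C@@H]1OC[C@@H]2C(=O)OC[C@@H]21)N1[C@H](Cc2ccccc2)COC1=O
F2 | step 10 | (4R)-4-benzyl-3-[(2R,3S)-3-[4-(tert-butyldimethylsilyloxy)-3-methoxyphenyl]-2-{2,6-dimethoxy-4-[(1R,5R,6R)-2-oxo-3,7-dioxabicyclo[3.3.0]oct-6-yl]phenoxy}-3-hydroxypropanoyl]-1,3-oxazolidin-2-one | COc1cc([C@H](O)[C@H](C(=O)N2[C@H](Cc3ccccc3)COC2=O)Oc2c(OC)cc(cc2OC)[C@@H]2OC[C@@H]3C(=O)OC[C@@H]32)ccc1O[Si](C)(C)C(C)(C)C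
F3 | step 10 | (1R,5R,6R)-6-{4-[(1S,2S)-1-[4-(tert-butyldimethylsilyloxy)-3-methoxyphenyl]-1,3-dihydroxypropan-2-yl]oxy-3,5-dimethoxyphenyl}-3,7-dioxabicyclo[3.3.0]octan-2-one | COc1cc([C@H](O)[C@H](CO)Oc2c(OC)cc(cc2OC)[C@@H]2OC[C@@H]3C(=O)OC[C@@H]32)ccc1O[Si](C)(C)C(C)(C)C
F4 | step 10 | primary tert-butyldimethylsilyl ether of F3 | COc1cc([C@H](O)[C@H](CO[Si](C)(C)C(C)(C)C)Oc2c(OC)cc(cc2OC)[C@@H]2OC[C@@H]3C(=O)OC[C@@H]32)ccc1O[Si](C)(C)C(C)(C)C
F5 | step 10 | (1R,5R,6R)-6-{4-[(2S)-3-(tert-butyldimethylsilyloxy)-1-[4-(tert-butyldimethylsilyloxy)-3-methoxyphenyl]-1-oxopropan-2-yl]oxy-3,5-dimethoxyphenyl}-3,7-dioxabicyclo[3.3.0]octan-2-one | COc1cc(C(=O)[C@H](CO[Si](C)(C)C(C)(C)C)Oc2c(OC)cc(cc2OC)[C@@H]2OC[C@@H]3C(=O)OC[C@@H]32)ccc1O[Si](C)(C)C(C)(C)C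
F6 | step 10 | bis(tert-butyldimethylsilyl) ether of 24 (primary alcohol and phenol silylated, (1R,2S) side chain) | COc1cc([C@@H](O)[C@H](CO[Si](C)(C)C(C)(C)C)Oc2c(OC)cc(cc2OC)[C@@H]2OC[C@@H]3C(=O)OC[C@@H]32)ccc1O[Si](C)(C)C(C)(C)C
F7 | step 7 | (3R,4R)-4-{(R)-[4-(benzyloxy)-3,5-dimethoxyphenyl](hydroxy)methyl}-3-(hydroxymethyl)oxolan-2-one | OC[C@@H]1C(=O)OC[C@@H]1[C@@H](O)c1cc(OC)c(OCc2ccccc2)c(OC)c1
F8 | step 6 | (2R,3R)-2,3-bis[(benzyloxy)methyl]butanedioic acid | OC(=O)[C@@H](COCc1ccccc1)[C@H](COCc1ccccc1)C(O)=O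
F9 | step 6 | (2R,3R)-2,3-bis[(benzyloxy)methyl]-N1,N4-dimethoxy-N1,N4-dimethylbutanediamide | CON(C)C(=O)[C@@H](COCc1ccccc1)[C@H](COCc1ccccc1)C(=O)N(C)OC
F10 | step 6 | (2R,3R)-4-[4-(benzyloxy)-3,5-dimethoxyphenyl]-2,3-bis[(benzyloxy)methyl]-N-methoxy-N-methyl-4-oxobutanamide | CON(C)C(=O)[C@@H](COCc1ccccc1)[C@H](COCc1ccccc1)C(=O)c1cc(OC)c(OCc2ccccc2)c(OC)c1
F11 | step 6 | (2R,3R)-4-(4-hydroxy-3,5-dimethoxyphenyl)-2,3-bis(hydroxymethyl)-N-methoxy-N-methyl-4-oxobutanamide | CON(C)C(=O)[C@@H](CO)[C@H](CO)C(=O)c1cc(OC)c(O)c(OC)c1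
F12 | step 6 | (3R,4R)-4-(4-hydroxy-3,5-dimethoxybenzoyl)-3-(hydroxymethyl)oxolan-2-one | OC[C@@H]1C(=O)OC[C@@H]1C(=O)c1cc(OC)c(O)c(OC)c1
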